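The depside ester is disconnected last, and everything rests on building ring A one oxidation level below the arene, as a cyclohexane-1,3-dione. A single Michael–Claisen operation joins dimethyl malonate to (E)-hept-3-en-2-one, forming C1–C6 and C2–C3 and closing ring A with the propyl chain and the ester carbon already in place. The feature exploited is that C3 of ring A lies between the oxygens on C2 and C4: in the dione it is the enolic carbon flanked by both ketones, so chlorine enters at C3 rather than C5, and O4 is the less hindered oxygen that becomes the methyl ether during aromatisation. The precursor is simply the pair of commercial reagents.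

Key step: step 1

Remark: the dione compounds are drawn as single tautomers and the racemic trans dione as its (1S,6R) enantiomer; the carboxyl group of ring B is carried as a formyl group until the last step, so that no ester has to be removed from the finished depside.

Step 1
Reactants: 1 (E)-hept-3-en-2-one; 2 dimethyl malonate
Product: 4 methyl 2,4-dioxo-6-propylcyclohexane-1-carboxylate (racemic trans), via Michael adduct 3 (not isolated)
Conditions: NaOMe (1.1 equiv), MeOH, reflux; then cold aq. HCl
Reagents that add atoms: none
Why: Methoxide deprotonates the malonate, the soft stabilised carbanion adds 1,4 to the enone at the propyl-bearing carbon (C1–C6), and after proton transfer the terminal methyl ketone enolate attacks one malonate ester carbonyl and expels methoxide (C2–C3), the sequence being pulled forward by irreversible deprotonation of the acidic dione. The closest known reaction type is the Michael–Claisen (Dieckmann-type) cyclocondensation of malonates with alk-3-en-2-ones to 6-alkyl-2,4-dioxocyclohexanecarboxylates. Ring A closes in a 6-exo-trig mode, the attacked ester C=O lying outside the new ring. C6 is set in the conjugate addition with no chiral element present and C1 is the epimerisable β-keto ester carbon, so the product should settle under thermodynamic control as the racemic trans (diequatorial) isomer, and both centres vanish on aromatisation. The step needs only 1,4- before 1,2-addition and closure through the methyl group; the reversible addition of malonate to C=O secures the first, and the second follows because enolisation toward the internal CH2 or attack of the malonate carbon on the ketone could only close four-membered rings. Matching methoxide to the methyl esters excludes ester scrambling.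

Step 2
Reactants: 4 methyl 2,4-dioxo-6-propylcyclohexane-1-carboxylate; 5 N-chlorosuccinimide
Product: 6 methyl 3-chloro-4-hydroxy-2-oxo-6-propylcyclohex-3-ene-1-carboxylate (enol form of the 3-chloro-2,4-dione, racemic trans)
Conditions: NCS (1.0 equiv), CH2Cl2, 0 °C to rt
Reagents that add atoms: N-chlorosuccinimide 5, O=C1CCC(=O)N1Cl
Why: Electrophilic α-chlorination of a cyclic 1,3-dione, whose enol spans C2–C3–C4 and is nucleophilic at C3; C1 is also flanked by two carbonyls (ketone and ester) but is tertiary and far less acidic, so one equivalent of NCS should chlorinate C3 only, and the product enolises so that no new stereocentre persists.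

Step 3
Reactants: 6 methyl 3-chloro-4-hydroxy-2-oxo-6-propylcyclohex-3-ene-1-carboxylate
Product: 8 methyl 3-chloro-2-hydroxy-4-methoxy-6-propylbenzoate, via enol ether 7 (not isolated)
Conditions: I2 (2 equiv), MeOH, rt then reflux; aq. Na2S2O3 work-up
Reagents that add atoms: methanol, CO
Why: Iodine–methanol dehydrogenative aromatisation of a cyclohexane-1,3-dione, in which acid-catalysed exchange with methanol should first give the vinylogous methyl ester at the less hindered O4 (O2 sits between the C1 ester and the C3 chlorine and stays chelated), fixing chlorine on an sp2 carbon before iodination at C1 and loss of HI give the phenol tautomer and erase C1 and C6.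

Step 4
Reactants: 8 methyl 3-chloro-2-hydroxy-4-methoxy-6-propylbenzoate
Product: 9 3-chloro-2-hydroxy-4-methoxy-6-propylbenzoic acid
Conditions: KOH, DMSO/H2O, 80 °C; then cold 1 M HCl
Reagents that add atoms: potassium hydroxide (carboxyl oxygen), [K+].[OH-]
Why: Saponification of a hindered salicylate ester, which needs hot hydroxide in a dipolar solvent; the ring is held as the phenoxide–carboxylate dianion that does not decarboxylate, and cold acidification releases the acid without touching the aryl chloride or the methyl ether.

Step 5
Reactants: 10 5-propylbenzene-1,3-diol (divarinol)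
Product: 12 2,4-dihydroxy-6-propylbenzaldehyde, via iminium chloride 11 (not isolated)
Conditions: POCl3, DMF, 0 °C to rt; then H2O, aq. NaOAc
Reagents that add atoms: N,N-dimethylformamide (formyl carbon), CN(C)C=O; water (formyl oxygen), O
Why: Vilsmeier–Haack formylation, in which the chloroiminium ion should attack the resorcinol carbon para to one hydroxyl and ortho to the other (next to propyl) in preference to the crowded carbon between the two hydroxyls, and hydrolysis of iminium salt 11 frees the aldehyde.

Step 6
Reactants: 9 3-chloro-2-hydroxy-4-methoxy-6-propylbenzoic acid; 12 2,4-dihydroxy-6-propylbenzaldehyde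
Product: 14 4-formyl-3-hydroxy-5-propylphenyl 3-chloro-2-hydroxy-4-methoxy-6-propylbenzoate, via mixed anhydride 13 (not isolated)
Conditions: (CF3CO)2O, toluene, 0 °C to rt; then aq. NaHCO3
Reagents that add atoms: none
Why: Trifluoroacetic anhydride-mediated esterification, in which the mixed anhydride of the hindered electron-rich acid transfers its aroyl group (acylium-like) to the 4-OH of 12, the only phenol not hydrogen-bonded to a neighbouring carbonyl, and any aryl trifluoroacetate formed reversibly is cleaved in the bicarbonate wash.

Step 7
Reactants: 14 4-formyl-3-hydroxy-5-propylphenyl 3-chloro-2-hydroxy-4-methoxy-6-propylbenzoate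
Product: 15 3-chlorodivaricatic acid, 4-[(3-chloro-2-hydroxy-4-methoxy-6-propylbenzoyl)oxy]-2-hydroxy-6-propylbenzoic acid
Conditions: NaClO2, NaH2PO4, 2-methylbut-2-ene (large excess), t-BuOH/THF/H2O, 0 °C to rt
Reagents that add atoms: sodium chlorite (carboxyl oxygen), [Na+].[O-]Cl=O
Why: Pinnick (Lindgren) oxidation, in which chlorous acid adds to the aldehyde and fragments to the carboxylic acid at about pH 4, conditions under which the depside ester, the aryl chloride and the free phenols should survive while the alkene traps the hypochlorous acid.

Compound list
1 | (E)-hept-3-en-2-one | CCC/C=C/C(C)=O | starting material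
2 | dimethyl malonate | COC(=O)CC(=O)OC | starting material
3 | dimethyl 2-(2-oxoheptan-4-yl)propanedioate (Michael adduct, racemic, R drawn) | CCC[C@H](CC(C)=O)C(C(=O)OC)C(=O)OC | intermediate (not isolated)
4 | methyl 2,4-dioxo-6-propylcyclohexane-1-carboxylate (racemic trans, 1S,6R drawn) | CCC[C@@H]1CC(=O)CC(=O)[C@H]1C(=O)OC | intermediate
5 | N-chlorosuccinimide | O=C1CCC(=O)N1Cl | starting material
6 | methyl 3-chloro-4-hydroxy-2-oxo-6-propylcyclohex-3-ene-1-carboxylate (enol form of the 3-chloro-2,4-dione, racemic trans) | CCC[C@@H]1CC(O)=C(Cl)C(=O)[C@H]1C(=O)OC | intermediate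
7 | methyl 3-chloro-4-methoxy-2-oxo-6-propylcyclohex-3-ene-1-carboxylate (enol ether, racemic trans) | CCC[C@@H]1CC(OC)=C(Cl)C(=O)[C@H]1C(=O)OC | intermediate (not isolated)
8 | methyl 3-chloro-2-hydroxy-4-methoxy-6-propylbenzoate | CCCc1cc(OC)c(Cl)c(O)c1C(=O)OC | intermediate
9 | 3-chloro-2-hydroxy-4-methoxy-6-propylbenzoic acid | CCCc1cc(OC)c(Cl)c(O)c1C(=O)O | intermediate
10 | 5-propylbenzene-1,3-diol (divarinol) | CCCc1cc(O)cc(O)c1 | starting material
11 | [(2,4-dihydroxy-6-propylphenyl)methylidene]dimethylammonium chloride (iminium chloride) | CCCc1cc(O)cc(O)c1C=[N+](C)C.[Cl-] | intermediate (not isolated)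
12 | 2,4-dihydroxy-6-propylbenzaldehyde | CCCc1cc(O)cc(O)c1C=O | intermediate
13 | 3-chloro-2-hydroxy-4-methoxy-6-propylbenzoic trifluoroacetic anhydride (mixed anhydride) | CCCc1cc(OC)c(Cl)c(O)c1C(=O)OC(=O)C(F)(F)F | intermediate (not isolated)
14 | 4-formyl-3-hydroxy-5-propylphenyl 3-chloro-2-hydroxy-4-methoxy-6-propylbenzoate | CCCc1cc(OC(=O)c2c(CCC)cc(OC)c(Cl)c2O)cc(O)c1C=O | intermediate
15 | 3-chlorodivaricatic acid | CCCc1cc(OC(=O)c2c(CCC)cc(OC)c(Cl)c2O)cc(O)c1C(=O)O | target

Total step count: 7. Longest linear sequence: 6 steps (steps 1, 2, 3, 4, 6 and 7); step 5 is a one-step branch.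

Steps most likely to fail

Step 3. The hydrogen iodide released could strip chlorine from C3 by halogen transfer before the enol ether has formed, or dehydrogenation could outrun enol ether formation and leave O4 unmethylated. The fallback sets out from 6 and removes iodine and hydrogen iodide from the sequence. A second chlorination at C3 with NCS should give methyl 3,3-dichloro-2,4-dioxo-6-propylcyclohexane-1-carboxylate F1. Heating F1 in DMF containing HCl should transpose one chlorine to C1 or C5 and expel hydrogen chloride, the dehydrochlorinative aromatisation by which 2,2-dichlorocyclohexane-1,3-dione is turned into 2-chlororesorcinol, and give methyl 3-chloro-2,4-dihydroxy-6-propylbenzoate F2. Methylation of the unchelated 4-OH with MeI and K2CO3 in acetone returns to the route at 8.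

Step 2. Over-chlorination at C3, or competing chlorination at the C1 β-keto ester carbon followed by premature loss of HCl, would erode the site control. The fallback sets out from 4 and reverses the order of events. Iodine in methanol should aromatise the unchlorinated dione to methyl 2-hydroxy-4-methoxy-6-propylbenzoate F3. The arene is then chlorinated with SO2Cl2 and catalytic 2,2,6,6-tetramethylpiperidine in toluene, conditions that direct chlorine ortho to a free phenol (C3) rather than para (C5). Any C5 isomer is removed by chromatography, and the route is rejoined at 8.

Step 7. Hypochlorous acid that escapes the scavenger could chlorinate the electron-rich rings (C5 of ring A, C3 and C5 of ring B), and the chelated aldehyde could oxidise sluggishly. The fallback sets out from 10 (and uses 9) and carries the ring B carboxyl as an acid-labile ester. Carboxylation of divarinol with MeOMgOCO2Me in DMF at about 120 °C should give 2,4-dihydroxy-6-propylbenzoic acid F4, to be separated from any isomer carboxylated between the hydroxyls. N,N-dimethylformamide di-tert-butyl acetal in toluene converts it into tert-butyl 2,4-dihydroxy-6-propylbenzoate F5. Coupling with acid 9 by DCC and catalytic DMAP in CH2Cl2 should give tert-butyl 4-[(3-chloro-2-hydroxy-4-methoxy-6-propylbenzoyl)oxy]-2-hydroxy-6-propylbenzoate F6, and CF3CO2H in CH2Cl2 at 0 °C cleaves the tert-butyl ester to arrive at 15.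

Further compounds
F1 | step 3 | methyl 3,3-dichloro-2,4-dioxo-6-propylcyclohexane-1-carboxylate (racemic trans) | CCC[C@@H]1CC(=O)C(Cl)(Cl)C(=O)[C@H]1C(=O)OC
F2 | step 3 | methyl 3-chloro-2,4-dihydroxy-6-propylbenzoate | CCCc1cc(O)c(Cl)c(O)c1C(=O)OC
F3 | step 2 | methyl 2-hydroxy-4-methoxy-6-propylbenzoate | CCCc1cc(OC)cc(O)c1C(=O)OC
F4 | step 7 | 2,4-dihydroxy-6-propylbenzoic acid | CCCc1cc(O)cc(O)c1C(=O)O
F5 | step 7 | tert-butyl 2,4-dihydroxy-6-propylbenzoate | CCCc1cc(O)cc(O)c1C(=O)OC(C)(C)C
F6 | step 7 | tert-butyl 4-[(3-chloro-2-hydroxy-4-methoxy-6-propylbenzoyl)oxy]-2-hydroxy-6-propylbenzoate | CCCc1cc(OC(=O)c2c(CCC)cc(OC)c(Cl)c2O)cc(O)c1C(=O)OC(C)(C)C
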